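**Retrosynthetic overview**

- Feature: the dihydrofuran ring (O1, C2, C3, C3a, C7a) fused to the resorcinol-type benzene ring. The C2–H bond is benzylic and alpha to O1 and stands 1,5 to C3, which carries two aryl groups and can therefore be generated as a diaryl carbene.
- Target ⇒ cis-hexamethyl ether (six O–CH3 cleavages, C2 epimerised cis → trans in the same operation) ⇒ cis-6-bromo-dihydrobenzofuran + 4-methoxystyrene (C6–vinyl bond, Heck).
- cis-6-Bromo-dihydrobenzofuran ⇒ diaryl diazomethane carrying an ortho 2,4-dimethoxybenzyl ether (C2–C3 bond, enantioselective carbene C–H insertion) ⇒ hydrazone ⇒ benzophenone.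
- Benzophenone ⇒ 4-bromo-2,6-dimethoxybenzaldehyde + 1-bromo-3,5-dimethoxybenzene + 2,4-dimethoxybenzyl alcohol (O–CH2 by Mitsunobu, chelation-directed mono-demethylation, C3–aryl bond by Grignard addition and oxidation).
- Ring order: all four benzene rings are bought; the dihydrofuran ring is the only ring made, in step 7.

Key step: step 7

Remark on the chemistry: whichever enantiomer of Rh2(PTAD)4 delivers the (3S) configuration on this substrate is used, and nothing else in the route depends on that choice.

**Route**

Step 1
Reactants: 1 4-bromo-2,6-dimethoxybenzaldehyde; 2 1-bromo-3,5-dimethoxybenzene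
Product: 4 (4-bromo-2,6-dimethoxyphenyl)(3,5-dimethoxyphenyl)methanol (racemic), via 3,5-dimethoxyphenylmagnesium bromide 3 (not isolated)
Conditions: Mg, I2 (cat.), THF, reflux; then 1, THF, 0 °C → rt; aq. NH4Cl
Reagents that add atoms: none
Why: Grignard formation from the aryl bromide and 1,2-addition to the aldehyde should be clean because an arylmagnesium halide does not exchange with the aryl bromide of 1 at 0 °C, and the racemic carbinol centre is removed in step 2.

Step 2
Reactants: 4 (4-bromo-2,6-dimethoxyphenyl)(3,5-dimethoxyphenyl)methanol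
Product: 5 (4-bromo-2,6-dimethoxyphenyl)(3,5-dimethoxyphenyl)methanone
Conditions: Dess–Martin periodinane, CH2Cl2, rt
Reagents that add atoms: none
Why: Dess–Martin oxidation of a secondary benzhydrol to the benzophenone runs under near-neutral conditions that spare the electron-rich rings and the aryl bromide.

Step 3
Reactants: 5 (4-bromo-2,6-dimethoxyphenyl)(3,5-dimethoxyphenyl)methanone
Product: 6 (4-bromo-2-hydroxy-6-methoxyphenyl)(3,5-dimethoxyphenyl)methanone
Conditions: BCl3 (1.2 equiv), CH2Cl2, −78 → 0 °C; then H2O
Reagents that add atoms: none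
Why: Chelation-directed mono-demethylation, in which BCl3 bridges the carbonyl oxygen and one of the two equivalent ortho methoxy oxygens so that chloride cleaves only that methyl ether, the boron phenoxide then deactivating the second ortho group and the meta methoxy groups of the other ring having no chelating partner.

Step 4
Reactants: 6 (4-bromo-2-hydroxy-6-methoxyphenyl)(3,5-dimethoxyphenyl)methanone; 7 2,4-dimethoxybenzyl alcohol
Product: 8 [4-bromo-2-(2,4-dimethoxybenzyloxy)-6-methoxyphenyl](3,5-dimethoxyphenyl)methanone
Conditions: PPh3, DIAD, THF, 0 °C → rt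
Reagents that add atoms: none
Why: Mitsunobu etherification of the acidic ortho-acyl phenol with a primary benzylic alcohol installs the ether from the stable alcohol and avoids 2,4-dimethoxybenzyl chloride, which self-condenses on storage.

Step 5
Reactants: 8 [4-bromo-2-(2,4-dimethoxybenzyloxy)-6-methoxyphenyl](3,5-dimethoxyphenyl)methanone
Product: 9 [4-bromo-2-(2,4-dimethoxybenzyloxy)-6-methoxyphenyl](3,5-dimethoxyphenyl)methanone hydrazone (E/Z mixture)
Conditions: N2H4·H2O (excess), AcOH (cat.), n-BuOH, 110 °C, sealed tube
Reagents that add atoms: hydrazine (as the hydrate), NN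
Why: Acid-catalysed hydrazone condensation, pushed by excess hydrazine and heat because the carbonyl is flanked by two ortho substituents, with the hydrazone geometry of no consequence since both isomers give the same diazo compound.

Step 6
Reactants: 9 the hydrazone of ketone 8
Product: 10 [4-bromo-2-(2,4-dimethoxybenzyloxy)-6-methoxyphenyl](3,5-dimethoxyphenyl)diazomethane
Conditions: activated MnO2 (8 equiv), CH2Cl2, 0 °C → rt, dark; filtration through Celite, solution used at once
Reagents that add atoms: none
Why: Dehydrogenation of an N-unsubstituted hydrazone with activated MnO2 is the standard entry to diaryl diazomethanes, and the two ortho substituents at the diazo carbon should slow its bimolecular decay to the azine.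

Step 7
Reactants: 10 [4-bromo-2-(2,4-dimethoxybenzyloxy)-6-methoxyphenyl](3,5-dimethoxyphenyl)diazomethane
Product: 11 (2R,3S)-6-bromo-2-(2,4-dimethoxyphenyl)-3-(3,5-dimethoxyphenyl)-4-methoxy-2,3-dihydrobenzofuran (cis)
Conditions: Rh2(PTAD)4 (dirhodium tetrakis[(1-adamantyl)(N-phthalimido)acetate], 1 mol %, enantiomer giving the 3S dihydrobenzofuran), CH2Cl2, 0 °C, slow addition of 10
Reagents that add atoms: none
Why: The divalent rhodium dimer expels N2 from 10 and holds a carbene at C3 that bears two electron-rich aryl groups and is therefore weakly electrophilic and discriminating. It should insert into the OCH2 C–H bond of the benzyl ether by an asynchronous, hydride-transfer-like process in which hydrogen moves from C2 to C3 as the C2–C3 bond forms. The closest known reaction type is the dirhodium-catalysed enantioselective intramolecular C–H insertion of diaryl carbenes into benzylic ether C–H bonds, which gives 2,3-diaryl-2,3-dihydrobenzofurans. The dihydrofuran ring (O1, C2, C3, C3a, C7a) closes as a 1,5-insertion through a five-membered cyclic transition state. C3 is set by the chiral carboxylate ligands, which select the face of the carbene carbon, whereas C2 is set relative to C3 in the same compact transition state, which places both aryl groups on one face (cis); only C3 has to be right, since any (3S) trans isomer converges with the cis isomer in step 9. The step needs site selectivity for the benzylic CH2 over the C–H bonds of the neighbouring methoxy group, which are also 1,5, and this is secured by the far more hydridic C–H flanked by oxygen and the 2,4-dimethoxyphenyl ring, while slow addition and the doubly ortho-substituted diazo carbon hold back azine formation.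

Step 8
Reactants: 11 (2R,3S)-6-bromo-2-(2,4-dimethoxyphenyl)-3-(3,5-dimethoxyphenyl)-4-methoxy-2,3-dihydrobenzofuran; 12 4-methoxystyrene
Product: 13 (2R,3S)-2-(2,4-dimethoxyphenyl)-3-(3,5-dimethoxyphenyl)-4-methoxy-6-[(E)-2-(4-methoxyphenyl)ethenyl]-2,3-dihydrobenzofuran (cis)
Conditions: Pd(OAc)2 (5 mol %), P(o-tol)3 (10 mol %), Et3N, DMF, 110 °C
Reagents that add atoms: none
Why: Heck coupling of the aryl bromide with the terminal styrene should give the E-stilbene through syn insertion and syn beta-hydride elimination, and the basic medium touches neither C2 nor C3.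

Step 9
Reactants: 13 (2R,3S)-2-(2,4-dimethoxyphenyl)-3-(3,5-dimethoxyphenyl)-4-methoxy-6-[(E)-2-(4-methoxyphenyl)ethenyl]-2,3-dihydrobenzofuran
Product: 15 (2S,3S)-2-(2,4-dihydroxyphenyl)-3-(3,5-dihydroxyphenyl)-6-[(E)-2-(4-hydroxyphenyl)ethenyl]-2,3-dihydrobenzofuran-4-ol (trans; the target), via ring-opened C2 benzylic cation 14 (not isolated)
Conditions: BBr3 (12 equiv), CH2Cl2, −78 → 0 °C; then H2O, 0 °C
Reagents that add atoms: none
Why: BBr3 ether cleavage should remove all six methyl groups while the same acid ionises the O1–C2 bond to a benzylic cation stabilised by the ortho and para oxygens of the C2 aryl group, which recloses on the face away from the C3 aryl group to the more stable trans ring, so that C2 becomes S and C3 is untouched; once demethylated, the two ortho oxygens of the resorcinol ring are equivalent and closure through either gives the same compound.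

**Compound list**

1 | 4-bromo-2,6-dimethoxybenzaldehyde | COc1cc(Br)cc(OC)c1C=O | starting material
2 | 1-bromo-3,5-dimethoxybenzene | COc1cc(Br)cc(OC)c1 | starting material
3 | 3,5-dimethoxyphenylmagnesium bromide | COc1cc(OC)cc([Mg]Br)c1 | intermediate (not isolated)
4 | (4-bromo-2,6-dimethoxyphenyl)(3,5-dimethoxyphenyl)methanol, racemic | COc1cc(OC)cc(C(O)c2c(OC)cc(Br)cc2OC)c1 | intermediate
5 | (4-bromo-2,6-dimethoxyphenyl)(3,5-dimethoxyphenyl)methanone | COc1cc(OC)cc(C(=O)c2c(OC)cc(Br)cc2OC)c1 | intermediate
6 | (4-bromo-2-hydroxy-6-methoxyphenyl)(3,5-dimethoxyphenyl)methanone | COc1cc(OC)cc(C(=O)c2c(O)cc(Br)cc2OC)c1 | intermediate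
7 | 2,4-dimethoxybenzyl alcohol | COc1ccc(CO)c(OC)c1 | starting material
8 | [4-bromo-2-(2,4-dimethoxybenzyloxy)-6-methoxyphenyl](3,5-dimethoxyphenyl)methanone | COc1ccc(COc2cc(Br)cc(OC)c2C(=O)c2cc(OC)cc(OC)c2)c(OC)c1 | intermediate
9 | hydrazone of 8 (E/Z mixture) | COc1ccc(COc2cc(Br)cc(OC)c2C(=NN)c2cc(OC)cc(OC)c2)c(OC)c1 | intermediate
10 | [4-bromo-2-(2,4-dimethoxybenzyloxy)-6-methoxyphenyl](3,5-dimethoxyphenyl)diazomethane | COc1ccc(COc2cc(Br)cc(OC)c2C(=[N+]=[N-])c2cc(OC)cc(OC)c2)c(OC)c1 | intermediate
11 | (2R,3S)-cis-6-bromo-2-(2,4-dimethoxyphenyl)-3-(3,5-dimethoxyphenyl)-4-methoxy-2,3-dihydrobenzofuran | Brc1cc(OC)c2c(c1)O[C@@H](c1ccc(OC)cc1OC)[C@H]2c1cc(OC)cc(OC)c1 | intermediate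
12 | 4-methoxystyrene | COc1ccc(C=C)cc1 | starting material
13 | (2R,3S)-cis-2-(2,4-dimethoxyphenyl)-3-(3,5-dimethoxyphenyl)-4-methoxy-6-[(E)-2-(4-methoxyphenyl)ethenyl]-2,3-dihydrobenzofuran | COc1ccc(/C=C/c2cc(OC)c3c(c2)O[C@@H](c2ccc(OC)cc2OC)[C@H]3c2cc(OC)cc(OC)c2)cc1 | intermediate
14 | (S)-1-(2,4-dihydroxyphenyl)-2-(3,5-dihydroxyphenyl)-2-{2,6-dihydroxy-4-[(E)-2-(4-hydroxyphenyl)ethenyl]phenyl}ethylium, the ring-opened C2 benzylic cation (drawn with free phenols; in the flask its oxygens carry boron or methyl) | Oc1ccc([CH+][C@@H](c2cc(O)cc(O)c2)c2c(O)cc(/C=C/c3ccc(O)cc3)cc2O)c(O)c1 | intermediate (not isolated)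
15 | (2S,3S)-trans-2-(2,4-dihydroxyphenyl)-3-(3,5-dihydroxyphenyl)-6-[(E)-2-(4-hydroxyphenyl)ethenyl]-2,3-dihydrobenzofuran-4-ol | Oc1ccc(/C=C/c2cc(O)c3c(c2)O[C@H](c2ccc(O)cc2O)[C@H]3c2cc(O)cc(O)c2)cc1 | target

**Step count**

Total: 9 steps. Longest linear sequence: 9 steps (2 → 15).

**Steps most likely to fail**

1. Step 7. The carbene carbon is flanked by two ortho ether groups, so the catalyst pocket may discriminate its two faces poorly and the enantiomeric purity at C3 may be low; carbene dimerisation to the azine may also compete. The fallback sets out from diazo compound 10 and comes back at 11. Compound 10 is decomposed with achiral Rh2(OAc)4 in CH2Cl2 under slow addition, which should give 11 as a racemate with its mirror image, (2S,3R)-6-bromo-2-(2,4-dimethoxyphenyl)-3-(3,5-dimethoxyphenyl)-4-methoxy-2,3-dihydrobenzofuran F1. The two are separated by preparative chromatography on a chiral stationary phase (amylose or cellulose carbamate, supercritical CO2/MeOH), so that optical purity comes from resolution and not from the catalyst. Resolved 11 then continues with step 8.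

2. Step 9. Under BBr3 the electron-rich stilbene may be hydrobrominated or oligomerised. While the ring stands open, loss of the C3 proton or a 1,2-hydride shift may erode C3. The fallback sets out from bromide 11, before the stilbene exists, and comes back at target 15. BBr3 in CH2Cl2 (−78 → 0 °C) removes the five methyl ethers of 11 and epimerises C2, which should give (2S,3S)-trans-6-bromo-2-(2,4-dihydroxyphenyl)-3-(3,5-dihydroxyphenyl)-2,3-dihydrobenzofuran-4-ol F2. Ac2O and pyridine convert it into the pentaacetate of that pentaphenol F3. Heck coupling of this with commercial 4-acetoxystyrene (Pd(OAc)2, P(o-tol)3, Et3N, DMF, 100 °C) gives the hexaacetate of the target F4. Methanolysis (K2CO3, MeOH, 0 °C, then dilute acid) releases 15 without exposing the stilbene to a strong acid.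

3. Step 5. Condensation at a carbonyl shielded by two ortho substituents may stay incomplete. Under forcing conditions the hydrazone nitrogen may displace an ortho alkoxy group and close an indazole. The fallback sets out from ketone 8 and comes back at hydrazone 9. Lawesson's reagent in toluene at 90 °C turns the carbonyl into the far more electrophilic thiocarbonyl, giving [4-bromo-2-(2,4-dimethoxybenzyloxy)-6-methoxyphenyl](3,5-dimethoxyphenyl)methanethione F5. Hydrazine hydrate in THF/EtOH at room temperature then adds and expels hydrogen sulfide to give 9.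

**Further compounds**

F1 | step 7 | (2S,3R)-cis-6-bromo-2-(2,4-dimethoxyphenyl)-3-(3,5-dimethoxyphenyl)-4-methoxy-2,3-dihydrobenzofuran (mirror image of 11, formed with it as the racemate) | Brc1cc(OC)c2c(c1)O[C@H](c1ccc(OC)cc1OC)[C@@H]2c1cc(OC)cc(OC)c1
F2 | step 9 | (2S,3S)-trans-6-bromo-2-(2,4-dihydroxyphenyl)-3-(3,5-dihydroxyphenyl)-2,3-dihydrobenzofuran-4-ol | Brc1cc(O)c2c(c1)O[C@H](c1ccc(O)cc1O)[C@H]2c1cc(O)cc(O)c1
F3 | step 9 | pentaacetate of F2, (2S,3S)-trans | Brc1cc(OC(C)=O)c2c(c1)O[C@H](c1ccc(OC(C)=O)cc1OC(C)=O)[C@H]2c1cc(OC(C)=O)cc(OC(C)=O)c1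
F4 | step 9 | hexaacetate of 15, (2S,3S)-trans, E-alkene | CC(=O)Oc1ccc(/C=C/c2cc(OC(C)=O)c3c(c2)O[C@H](c2ccc(OC(C)=O)cc2OC(C)=O)[C@H]3c2cc(OC(C)=O)cc(OC(C)=O)c2)cc1
F5 | step 5 | [4-bromo-2-(2,4-dimethoxybenzyloxy)-6-methoxyphenyl](3,5-dimethoxyphenyl)methanethione | COc1ccc(COc2cc(Br)cc(OC)c2C(=S)c2cc(OC)cc(OC)c2)c(OC)c1
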